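The route disconnects ring A between C4 and C5 (C5 carries the methylidene, C6 is the spiro atom, C2 the ring A bromine). C5 and C2 lie 1,4 across ring A, so in the precursor they are bridged by oxygen as a γ-lactone spiro-fused to ring B, made by Diels–Alder addition of isoprene to an enantioenriched α-methylene lactone. In the key step a samarium carbanion at C4 attacks the lactone carbonyl C5: one operation closes ring A, excises the lactone oxygen from C5 and frees the C2 carbinol, which then directs the ring B epoxidation and is finally inverted to the bromide. The C2 stereocentre controls the spiro centre in the cycloaddition.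

Key step: step 5

Remark: atom labels C1–C11 in the text are those of the target (C1 = CMe2, C2 = CHBr, C3, C4 = CH2, C5 = C(=CH2), C6 = spiro atom, C7, C8 = CHBr, C9 = C(CH3)Cl, C10, C11); locants in the systematic names of intermediates may differ. Assumption: the ligand enantiomer in step 1 is the one that delivers the 3S carbinol.

Step 1
Reactants: 1 3-[(tert-butyldimethylsilyl)oxy]propanal; 2 3-chloro-3-methylbut-1-yne
Product: 4 (3S)-1-[(tert-butyldimethylsilyl)oxy]-4,4-dimethylhex-5-yn-3-ol, via trimethylsilyl ether 3 (not isolated)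
Conditions: CrCl2 (10 mol %), chiral tridentate bis(oxazolinyl)carbazole ligand (12 mol %), Mn powder (2 equiv), Me3SiCl (1.5 equiv), i-Pr2NEt (30 mol %), THF, rt; then K2CO3 (cat.), MeOH
Reagents that add atoms: none
Why: Catalytic asymmetric Nozaki–Hiyama–Kishi propargylation, in which the allenylchromium species from the tertiary propargylic chloride should add through its dimethyl-substituted terminus in a closed six-membered transition state, forming the C1–C2 bond with the gem-dimethyl group in place and setting C2 as S under ligand control.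

Step 2
Reactants: 4 (3S)-1-[(tert-butyldimethylsilyl)oxy]-4,4-dimethylhex-5-yn-3-ol
Product: 5 (5S)-5-{2-[(tert-butyldimethylsilyl)oxy]ethyl}-4,4-dimethyl-3-methylideneoxolan-2-one
Conditions: PdCl2 (5 mol %), PPh3 (10 mol %), SnCl2 (5 mol %), CO (8 atm), MeCN, 75 °C
Reagents that add atoms: carbon monoxide, [C-]#[O+]
Why: Palladium-catalysed cyclocarbonylation of a but-3-yn-1-ol, in which an alkoxycarbonylpalladium species should add cis across the alkyne and protonolysis gives the α-methylene-γ-butyrolactone, so that CO becomes C5 and the C2 stereocentre is untouched.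

Step 3
Reactants: 5 (5S)-5-{2-[(tert-butyldimethylsilyl)oxy]ethyl}-4,4-dimethyl-3-methylideneoxolan-2-one; 6 isoprene (2-methylbuta-1,3-diene)
Product: 7 (3S,5S)-3-{2-[(tert-butyldimethylsilyl)oxy]ethyl}-4,4,8-trimethyl-2-oxaspiro[4.5]dec-7-en-1-one
Conditions: isoprene (10 equiv), Me2AlCl (1.2 equiv), CH2Cl2, −40 to 0 °C
Reagents that add atoms: none
Why: Lewis-acid-promoted Diels–Alder reaction of the α-methylene lactone, in which carbonyl coordination should enforce the para orientation (methyl-bearing carbon 1,4 to the new quaternary carbon) and the diene should approach the methylidene face anti to the side chain at C2, which sets the spiro centre C6 relative to C2.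

Step 4
Reactants: 7 (3S,5S)-3-{2-[(tert-butyldimethylsilyl)oxy]ethyl}-4,4,8-trimethyl-2-oxaspiro[4.5]dec-7-en-1-one
Product: 8 (3S,5S)-3-(2-bromoethyl)-4,4,8-trimethyl-2-oxaspiro[4.5]dec-7-en-1-one
Conditions: Ph3PBr2 (1.3 equiv), CH2Cl2, 0 °C to rt
Reagents that add atoms: dibromotriphenylphosphorane, BrP(Br)(c1ccccc1)(c1ccccc1)c1ccccc1
Why: Dibromotriphenylphosphorane converts a primary silyl ether directly into the bromide through an alkoxyphosphonium bromide and SN2 displacement at the primary carbon, which should leave the lactone and the trisubstituted alkene untouched.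

Step 5
Reactants: 8 (3S,5S)-3-(2-bromoethyl)-4,4,8-trimethyl-2-oxaspiro[4.5]dec-7-en-1-one
Product: 11 (4S,6S)-4-hydroxy-5,5,9-trimethylspiro[5.5]undec-8-en-1-one, via alkylsamarium diiodide 9 (not isolated), via bridged diiodosamarium hemiketalate 10 (not isolated)
Conditions: SmI2 (2.2 equiv, 0.1 M in THF, added over 1 h), HMPA (8 equiv), THF, −40 to 0 °C; aq. NH4Cl
Reagents that add atoms: none
Why: SmI2 should reduce the primary C–Br bond of 8 by two single-electron transfers to the alkylsamarium 9, whose carbanionic C4 adds to the lactone carbonyl C5 through a 5-membered transition state (C4–C3–C2–O–C5) to give the bridged hemiketalate 10, and aqueous work-up breaks the C5–O bond so that C5 emerges as the ring A ketone and the former lactone oxygen as the C2 carbinol. The closest known reaction type is the SmI2-promoted intramolecular Barbier-type nucleophilic acyl substitution of halo esters and halo lactones. Ring A is closed by a 6-exo-trig attack on the carbonyl (5-exo-trig when counted through the oxygen tether), and the lactone ring is opened in the same operation. No stereocentre is created: C2 keeps its S configuration because its C–O bond is not touched, and the quaternary spiro centre C6 cannot epimerise. The step needs chemoselective reduction of the alkyl bromide in the presence of the lactone and the ring B alkene, which the far easier reduction of C–Br by SmI2–HMPA should secure, and it needs the new ketone to stay out of reach of the reductant, which the persistence of 10 until work-up and the slow addition of SmI2 should secure.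

Step 6
Reactants: 11 (4S,6S)-4-hydroxy-5,5,9-trimethylspiro[5.5]undec-8-en-1-one
Product: 12 (2S,6R)-1,1,9-trimethyl-5-methylidenespiro[5.5]undec-8-en-2-ol
Conditions: Ph3PCH3Br (4 equiv), KOt-Bu (4 equiv), PhMe, 90 °C
Reagents that add atoms: methyltriphenylphosphonium bromide, C[P+](c1ccccc1)(c1ccccc1)c1ccccc1.[Br-]
Why: Wittig methylenation with excess ylide at elevated temperature should overcome the hindrance of the ketone next to the spiro centre, the C2 hydroxyl being carried through as its potassium alkoxide and no stereocentre being affected.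

Step 7
Reactants: 12 (2S,6R)-1,1,9-trimethyl-5-methylidenespiro[5.5]undec-8-en-2-ol
Product: 13 (2S,6R,8R,9S)-8,9-epoxy-1,1,9-trimethyl-5-methylidenespiro[5.5]undecan-2-ol (oxirane oxygen on the ring B face that carries C1)
Conditions: VO(acac)2 (5 mol %), t-BuOOH (1.5 equiv, in decane), CH2Cl2, 0 °C to rt
Reagents that add atoms: tert-butyl hydroperoxide, CC(C)(C)OO
Why: Hydroxyl-directed vanadium-catalysed epoxidation, in which the C2 hydroxyl lies syn to C7 on ring A and under the ring B face that carries C1, so the vanadium-bound peroxide should be delivered to that face of the electron-rich trisubstituted alkene in preference to the 1,1-disubstituted methylidene, setting C8 as R and C9 as S.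

Step 8
Reactants: 13 (2S,6R,8R,9S)-8,9-epoxy-1,1,9-trimethyl-5-methylidenespiro[5.5]undecan-2-ol
Product: 14 (2S,6R,8R,9R)-9-chloro-1,1,9-trimethyl-5-methylidenespiro[5.5]undecane-2,8-diol
Conditions: HCl (1.05 equiv, 1 M in Et2O), CH2Cl2, −78 °C
Reagents that add atoms: hydrogen chloride, Cl
Why: Acid-promoted epoxide opening of Markovnikov type, in which chloride should attack the tertiary carbon C9 from the face opposite the oxirane oxygen (inversion) and leave the C8 oxygen in place trans to chlorine, while the low temperature and single equivalent of acid should keep the methylidene from being protonated.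

Step 9
Reactants: 14 (2S,6R,8R,9R)-9-chloro-1,1,9-trimethyl-5-methylidenespiro[5.5]undecane-2,8-diol
Product: 15 (2R,6R,8S,9R)-2,8-dibromo-9-chloro-1,1,9-trimethyl-5-methylidenespiro[5.5]undecane
Conditions: CBr4 (6 equiv), P(n-C8H17)3 (6 equiv), PhMe, 70 °C
Reagents that add atoms: carbon tetrabromide, BrC(Br)(Br)Br
Why: Twofold Appel reaction, in which each secondary carbinol (neopentyl-type C2 and β-chloro C8) is activated as an alkoxyphosphonium ion and displaced by bromide with inversion, which should turn 2S into 2R and place the C8 bromine cis to the C9 chlorine.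

Compound list
1 | 3-[(tert-butyldimethylsilyl)oxy]propanal | O=CCCO[Si](C)(C)C(C)(C)C | starting material
2 | 3-chloro-3-methylbut-1-yne | C#CC(C)(C)Cl | starting material
3 | (3S)-1-[(tert-butyldimethylsilyl)oxy]-4,4-dimethyl-3-[(trimethylsilyl)oxy]hex-5-yne | C#CC(C)(C)[C@@H](O[Si](C)(C)C)CCO[Si](C)(C)C(C)(C)C | intermediate
4 | (3S)-1-[(tert-butyldimethylsilyl)oxy]-4,4-dimethylhex-5-yn-3-ol | C#CC(C)(C)[C@@H](O)CCO[Si](C)(C)C(C)(C)C | intermediate
5 | (5S)-5-{2-[(tert-butyldimethylsilyl)oxy]ethyl}-4,4-dimethyl-3-methylideneoxolan-2-one | C=C1C(=O)O[C@@H](CCO[Si](C)(C)C(C)(C)C)C1(C)C | intermediate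
6 | isoprene (2-methylbuta-1,3-diene) | C=CC(C)=C | starting material
7 | (3S,5S)-3-{2-[(tert-butyldimethylsilyl)oxy]ethyl}-4,4,8-trimethyl-2-oxaspiro[4.5]dec-7-en-1-one | O=C1O[C@@H](CCO[Si](C)(C)C(C)(C)C)C(C)(C)[C@@]12CCC(C)=CC2 | intermediate
8 | (3S,5S)-3-(2-bromoethyl)-4,4,8-trimethyl-2-oxaspiro[4.5]dec-7-en-1-one | O=C1O[C@@H](CCBr)C(C)(C)[C@@]12CCC(C)=CC2 | intermediate
9 | {2-[(3S,5S)-4,4,8-trimethyl-1-oxo-2-oxaspiro[4.5]dec-7-en-3-yl]ethyl}samarium diiodide | O=C1O[C@@H](CC[Sm](I)I)C(C)(C)[C@@]12CCC(C)=CC2 | intermediate
10 | bridged hemiketalate: C5 carries the diiodosamarium alkoxide, is bonded to C4 and C6 and is still joined to C2 through the former lactone oxygen (7-oxabicyclo[2.2.1]heptane core spiro-fused to ring B) | [O-][C@]12CC[C@H](O1)C(C)(C)[C@@]23CCC(C)=CC3.[Sm+3].[I-].[I-] | intermediate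
11 | (4S,6S)-4-hydroxy-5,5,9-trimethylspiro[5.5]undec-8-en-1-one | O=C1CC[C@H](O)C(C)(C)[C@@]12CCC(C)=CC2 | intermediate
12 | (2S,6R)-1,1,9-trimethyl-5-methylidenespiro[5.5]undec-8-en-2-ol | C=C1CC[C@H](O)C(C)(C)[C@@]12CCC(C)=CC2 | intermediate
13 | (2S,6R,8R,9S)-8,9-epoxy-1,1,9-trimethyl-5-methylidenespiro[5.5]undecan-2-ol | C=C1CC[C@H](O)C(C)(C)[C@@]12CC[C@]3(C)O[C@@H]3C2 | intermediate
14 | (2S,6R,8R,9R)-9-chloro-1,1,9-trimethyl-5-methylidenespiro[5.5]undecane-2,8-diol | C=C1CC[C@H](O)C(C)(C)[C@@]12CC[C@@](C)(Cl)[C@H](O)C2 | intermediate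
15 | (2R,6R,8S,9R)-2,8-dibromo-9-chloro-1,1,9-trimethyl-5-methylidenespiro[5.5]undecane | C=C1CC[C@@H](Br)C(C)(C)[C@@]12CC[C@@](C)(Cl)[C@@H](Br)C2 | target

Total step count: 9
Longest linear sequence: 9 steps (1 to 15)

Steps most likely to fail

Step 9. Two hindered carbinols must each be substituted with inversion. Elimination, a 1,2-methyl shift at the neopentyl-type C2, or chlorine participation at C8 (retention or halogen migration) may compete. Fallback: the ring B halogens are built from the alkene, not from the chlorohydrin. Setting out from 12, a single Appel substitution (CBr4, P(n-C8H17)3, PhMe, 70 °C) should give (2R,6R)-2-bromo-1,1,9-trimethyl-5-methylidenespiro[5.5]undec-8-ene F1. Anti addition of PhSeCl to the ring B alkene under equilibrating conditions (CH2Cl2, −78 °C to rt), with selenium entering on the face that carries C1 and chloride at tertiary C9, should give (2R,6R,8R,9R)-2-bromo-9-chloro-1,1,9-trimethyl-5-methylidene-8-(phenylselanyl)spiro[5.5]undecane F2. One equivalent of Br2 (CH2Cl2, −78 to 0 °C) should then oxidise selenium to the tetravalent dibromide, which bromide displaces at C8 with inversion, coming back to the route at 15.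

Step 8. Chloride may attack the secondary carbon C8, the acid may promote ether formation between the C2 hydroxyl and the C5 methylidene, or a hydride shift may give a ketone. Fallback: the ring B functionalisation is moved ahead of the methylenation so that no acid-sensitive methylidene is present. Setting out from 11, the same hydroxyl-directed epoxidation (VO(acac)2, t-BuOOH) should give (4S,6S,8R,9S)-8,9-epoxy-4-hydroxy-5,5,9-trimethylspiro[5.5]undecan-1-one F3. Opening with HCl at −78 °C should give (4S,6S,8R,9R)-9-chloro-4,8-dihydroxy-5,5,9-trimethylspiro[5.5]undecan-1-one F4. Twofold Appel substitution should give (4R,6S,8S,9R)-4,8-dibromo-9-chloro-5,5,9-trimethylspiro[5.5]undecan-1-one F5. Methylenation under non-basic conditions (Cp2TiMe2, PhMe, 70 °C) comes back to the route at 15.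

Step 1. Enantioselectivity may be insufficient with the hindered dimethyl-substituted allenylchromium species, or bond formation may occur through the unsubstituted terminus. Fallback: the stereocentre is set by reagent-controlled ketone reduction. Setting out from 1 and 2, a zinc-mediated Barbier propargylation (Zn, THF–aq. NH4Cl) should give racemic 1-[(tert-butyldimethylsilyl)oxy]-4,4-dimethylhex-5-yn-3-ol F6. Dess–Martin periodinane oxidation should give 1-[(tert-butyldimethylsilyl)oxy]-4,4-dimethylhex-5-yn-3-one F7. Corey–Bakshi–Shibata reduction with (R)-1-methyl-3,3-diphenyltetrahydro-1H,3H-pyrrolo[1,2-c][1,3,2]oxazaborole and catecholborane (PhMe, −78 °C; catecholborane spares the terminal alkyne) should give the 3S carbinol, coming back to the route at 4.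

Further compounds
F1 | step 9 | (2R,6R)-2-bromo-1,1,9-trimethyl-5-methylidenespiro[5.5]undec-8-ene | C=C1CC[C@@H](Br)C(C)(C)[C@@]12CCC(C)=CC2
F2 | step 9 | (2R,6R,8R,9R)-2-bromo-9-chloro-1,1,9-trimethyl-5-methylidene-8-(phenylselanyl)spiro[5.5]undecane | C=C1CC[C@@H](Br)C(C)(C)[C@@]12CC[C@@](C)(Cl)[C@H]([Se]c3ccccc3)C2
F3 | step 8 | (4S,6S,8R,9S)-8,9-epoxy-4-hydroxy-5,5,9-trimethylspiro[5.5]undecan-1-one | O=C1CC[C@H](O)C(C)(C)[C@@]12CC[C@]3(C)O[C@@H]3C2
F4 | step 8 | (4S,6S,8R,9R)-9-chloro-4,8-dihydroxy-5,5,9-trimethylspiro[5.5]undecan-1-one | O=C1CC[C@H](O)C(C)(C)[C@@]12CC[C@@](C)(Cl)[C@H](O)C2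
F5 | step 8 | (4R,6S,8S,9R)-4,8-dibromo-9-chloro-5,5,9-trimethylspiro[5.5]undecan-1-one | O=C1CC[C@@H](Br)C(C)(C)[C@@]12CC[C@@](C)(Cl)[C@@H](Br)C2
F6 | step 1 | racemic 1-[(tert-butyldimethylsilyl)oxy]-4,4-dimethylhex-5-yn-3-ol | C#CC(C)(C)C(O)CCO[Si](C)(C)C(C)(C)C
F7 | step 1 | 1-[(tert-butyldimethylsilyl)oxy]-4,4-dimethylhex-5-yn-3-one | C#CC(C)(C)C(=O)CCO[Si](C)(C)C(C)(C)C
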